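**Retrosynthetic overview**

1. Ring letters: A is the benzo ring of the chromanone, C the pyranone, B the 3-aryl ring, D the 2,2-dimethylpyran fused to B. The silyl groups come off last; the C3 stereocentre is set by asymmetric transfer hydrogenation with dynamic kinetic resolution of the racemic isoflavanone, followed by re-oxidation of C4.
2. The isoflavanone comes from the isoflavone by 1,4-reduction. The isoflavone comes from Suzuki coupling across C3–C1' of a 3-iodochromone (ring C closed from an acetophenone enaminone) with the ring B/D boronate.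
3. Ring D is closed by forming the bond between C3 and the quaternary C2 of the chromene. A catechol acetonide with an ortho vinyl group is isomerised by a silyl triflate (ketal ionisation, Prins closure, proton loss). This gives the pyran ring, the C3=C4 alkene and the silyl-protected C8 oxygen in one operation.
4. Enabling feature: the pyran oxygen O1 (on C8a) and the hydroxyl on C8 sit on adjacent carbons of ring B, a catechol. C2 with its two methyl groups can therefore start as the isopropylidene carbon bridging these two oxygens, while C3 and C4 start as a vinyl group on C4a.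
5. Order of ring formation: ring D (step 4), ring C (step 7), union of the halves (step 8); rings A and B are bought.

Key step: step 4

Assumption: the (S,S)-TsDPEN ruthenium catalyst is assigned to the (3S,4S)-alcohol from the sense it shows with benzo-fused cyclic ketones; should the sense be reversed, the (R,R)-catalyst is used.

**Route**

Step 1
Reactants: 1 5-bromo-2-hydroxy-3-methoxybenzaldehyde
Product: 2 5-bromo-2,3-dihydroxybenzaldehyde
Conditions: BBr3, CH2Cl2, −78 °C → rt; then H2O
Reagents that add atoms: none
Why: Lewis-acid cleavage of the aryl methyl ether, assisted by the neighbouring phenol, should leave the aldehyde and the aryl bromide untouched at low temperature.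

Step 2
Reactants: 2 5-bromo-2,3-dihydroxybenzaldehyde
Product: 3 6-bromo-2,2-dimethyl-1,3-benzodioxole-4-carbaldehyde
Conditions: Me2C(OMe)2, p-TsOH·H2O (cat.), toluene, reflux (4 Å MS Soxhlet); then 1 M HCl/THF, rt
Reagents that add atoms: 2,2-dimethoxypropane, COC(C)(C)OC
Why: Acid-catalysed transketalisation of the catechol is driven by removal of methanol, and any dimethyl acetal formed at the aldehyde should hydrolyse in the acidic wash while the catechol ketal survives.

Step 3
Reactants: 3 6-bromo-2,2-dimethyl-1,3-benzodioxole-4-carbaldehyde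
Product: 4 6-bromo-4-ethenyl-2,2-dimethyl-1,3-benzodioxole
Conditions: Ph3PCH3Br, KOt-Bu, THF, 0 °C → rt
Reagents that add atoms: methyltriphenylphosphonium bromide, C[P+](c1ccccc1)(c1ccccc1)c1ccccc1.[Br-]
Why: Wittig methylenation of the aromatic aldehyde with the non-stabilised ylide; the ketal and the aryl bromide are inert to it.

Step 4
Reactants: 4 6-bromo-4-ethenyl-2,2-dimethyl-1,3-benzodioxole
Product: 7 [(6-bromo-2,2-dimethyl-2H-chromen-8-yl)oxy](tert-butyl)dimethylsilane, via aryl oxocarbenium triflate 5 (not isolated), via chroman-4-yl cation triflate 6 (not isolated)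
Conditions: TBSOTf (1.3 equiv), 2,6-di-tert-butyl-4-methylpyridine (1.5 equiv), CH2Cl2 (0.02 M), −40 °C → rt
Reagents that add atoms: tert-butyldimethylsilyl trifluoromethanesulfonate, CC(C)(C)[Si](C)(C)OS(=O)(=O)C(F)(F)F
Why: Proposed new method: TBSOTf should silylate the less hindered ketal oxygen (on the carbon remote from the vinyl group) and the ketal should ionise to aryl oxocarbenium ion 5, whose carbon (future C2) is attacked by the terminal vinyl carbon (future C3) in a Prins closure. The 4-chromanyl cation 6, stabilised by the ortho ring oxygen, then loses a C3 proton to the hindered pyridine, so the pyran ring, the C3=C4 alkene and the silyl-protected C8 phenol arise together. The closest known reaction types are the Petasis–Ferrier rearrangement (Lewis-acid opening of a cyclic acetal to a tethered oxocarbenium ion, then C–C closure) and the acetal-initiated Prins and Prins–pinacol cyclisations of 4-alkenyl-1,3-dioxolanes; new here are the catechol ketal as oxocarbenium source and the styrene as π-nucleophile. The ring closes 6-endo-trig at the styrene (equally a cationic 2-oxonia 6π electrocyclisation through the arene), the 5-exo mode being excluded because it would give a primary cation; no stereocentre is formed. The step needs the productive site of ionisation and ring closure ahead of styrene oligomerisation: ionisation at the other oxygen gives an oxocarbenium ion with no alkene in reach and should return to the ketal, and the proton-poor, dilute medium should keep the vinyl group from cationic polymerisation.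

Step 5
Reactants: 7 [(6-bromo-2,2-dimethyl-2H-chromen-8-yl)oxy](tert-butyl)dimethylsilane
Product: 8 tert-butyldimethyl{[2,2-dimethyl-6-(4,4,5,5-tetramethyl-1,3,2-dioxaborolan-2-yl)-2H-chromen-8-yl]oxy}silane
Conditions: B2pin2, Pd(dppf)Cl2 (3 mol%), KOAc, 1,4-dioxane, 85 °C
Reagents that add atoms: bis(pinacolato)diboron, CC1(C)OB(OC1(C)C)B1OC(C)(C)C(C)(C)O1
Why: Miyaura borylation: the unhindered aryl bromide adds to zerovalent palladium, acetate-assisted transmetalation with B2pin2 follows, and the aryl silyl ether and chromene alkene are inert to KOAc.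

Step 6
Reactants: 9 1-(2,4-dihydroxy-6-methoxyphenyl)ethan-1-one
Product: 10 1-{2-hydroxy-6-methoxy-4-[(triisopropylsilyl)oxy]phenyl}ethan-1-one
Conditions: TIPSCl, imidazole, DMF, 0 °C → rt
Reagents that add atoms: triisopropylsilyl chloride, CC(C)[Si](Cl)(C(C)C)C(C)C
Why: Silylation should take the more acidic 4-hydroxyl, because the 2-hydroxyl is held in a hydrogen bond to the acetyl group and stays free for the later closure of ring C.

Step 7
Reactants: 10 1-{2-hydroxy-6-methoxy-4-[(triisopropylsilyl)oxy]phenyl}ethan-1-one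
Product: 12 3-iodo-5-methoxy-7-[(triisopropylsilyl)oxy]-4H-chromen-4-one, via enaminone 11 (not isolated)
Conditions: Me2NCH(OMe)2, toluene, 95 °C; concentrate; then I2, pyridine, CHCl3, rt
Reagents that add atoms: N,N-dimethylformamide dimethyl acetal, COC(OC)N(C)C; iodine, II
Why: Condensation of the methyl ketone with the amide acetal gives the enaminone, and iodine then iodinates its α-carbon so that the phenol closes ring C onto the iminium carbon with loss of dimethylamine (iodine-mediated enaminone cyclisation to a 3-iodochromone).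

Step 8
Reactants: 8 tert-butyldimethyl{[2,2-dimethyl-6-(4,4,5,5-tetramethyl-1,3,2-dioxaborolan-2-yl)-2H-chromen-8-yl]oxy}silane, 12 3-iodo-5-methoxy-7-[(triisopropylsilyl)oxy]-4H-chromen-4-one
Product: 13 3-{8-[(tert-butyldimethylsilyl)oxy]-2,2-dimethyl-2H-chromen-6-yl}-5-methoxy-7-[(triisopropylsilyl)oxy]-4H-chromen-4-one
Conditions: Pd(dppf)Cl2 (5 mol%), K3PO4, 1,4-dioxane/H2O (10:1), 60 °C
Reagents that add atoms: none
Why: Suzuki–Miyaura coupling of a 3-iodochromone with an aryl pinacol boronate is the standard isoflavone assembly, and the phosphate base at moderate temperature is chosen to spare the aryl silyl ethers and the chromone.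

Step 9
Reactants: 13 3-{8-[(tert-butyldimethylsilyl)oxy]-2,2-dimethyl-2H-chromen-6-yl}-5-methoxy-7-[(triisopropylsilyl)oxy]-4H-chromen-4-one
Product: 15 rac-3-{8-[(tert-butyldimethylsilyl)oxy]-2,2-dimethyl-2H-chromen-6-yl}-5-methoxy-7-[(triisopropylsilyl)oxy]chroman-4-one, via lithium enolate 14 (not isolated)
Conditions: LiBH(s-Bu)3 (L-Selectride), THF, −78 → −40 °C; then AcOH, −78 °C → rt
Reagents that add atoms: none
Why: 1,4-Reduction of the isoflavone by the bulky hydride gives the enolate, which is protected from over-reduction until the acidic quench; C3 is formed racemic here on purpose and the chromene alkene is not touched.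

Step 10
Reactants: 15 rac-3-{8-[(tert-butyldimethylsilyl)oxy]-2,2-dimethyl-2H-chromen-6-yl}-5-methoxy-7-[(triisopropylsilyl)oxy]chroman-4-one
Product: 16 (3S,4S)-3-{8-[(tert-butyldimethylsilyl)oxy]-2,2-dimethyl-2H-chromen-6-yl}-5-methoxy-7-[(triisopropylsilyl)oxy]chroman-4-ol (3,4-cis)
Conditions: RuCl[(S,S)-TsDPEN](p-cymene) (5 mol%), HCO2H/Et3N (1:2), EtOAc, 40 °C
Reagents that add atoms: none
Why: Noyori asymmetric transfer hydrogenation with dynamic kinetic resolution: the excess amine racemises the labile C3 of the ketone while the (S,S)-catalyst should reduce the (3S)-ketone much faster, hydride adding to C4 on the face away from the 3-aryl group, so (4S) is fixed by the catalyst and (3S) by the cis relationship; the amine-rich medium also protects the acid-sensitive benzylic alcohol.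

Step 11
Reactants: 16 (3S,4S)-3-{8-[(tert-butyldimethylsilyl)oxy]-2,2-dimethyl-2H-chromen-6-yl}-5-methoxy-7-[(triisopropylsilyl)oxy]chroman-4-ol
Product: 17 (3S)-3-{8-[(tert-butyldimethylsilyl)oxy]-2,2-dimethyl-2H-chromen-6-yl}-5-methoxy-7-[(triisopropylsilyl)oxy]chroman-4-one
Conditions: Dess–Martin periodinane, NaHCO3, CH2Cl2, 0 °C → rt
Reagents that add atoms: none
Why: Dess–Martin oxidation of the benzylic alcohol under buffered, near-neutral conditions should return the ketone without enolising C3, so the (3S) configuration from step 10 is carried over while C4 ceases to be a stereocentre.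

Step 12
Reactants: 17 (3S)-3-{8-[(tert-butyldimethylsilyl)oxy]-2,2-dimethyl-2H-chromen-6-yl}-5-methoxy-7-[(triisopropylsilyl)oxy]chroman-4-one
Product: 18 (3S)-7-hydroxy-3-(8-hydroxy-2,2-dimethyl-2H-chromen-6-yl)-5-methoxychroman-4-one
Conditions: Et3N·3HF, THF, 0 °C → rt; pH 7 buffer work-up
Reagents that add atoms: none
Why: Fluoride cleavage of both aryl silyl ethers in a mildly acidic medium should free the phenols without forming a phenoxide or an enolate, so C3 is not epimerised and the chromene is untouched.

**Compound list**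

1 | 5-bromo-2-hydroxy-3-methoxybenzaldehyde | COc1cc(Br)cc(C=O)c1O | starting material
2 | 5-bromo-2,3-dihydroxybenzaldehyde | O=Cc1cc(Br)cc(O)c1O | intermediate
3 | 6-bromo-2,2-dimethyl-1,3-benzodioxole-4-carbaldehyde | CC1(C)Oc2cc(Br)cc(C=O)c2O1 | intermediate
4 | 6-bromo-4-ethenyl-2,2-dimethyl-1,3-benzodioxole | CC1(C)Oc2cc(Br)cc(C=C)c2O1 | intermediate
5 | [4-bromo-2-(tert-butyldimethylsilyloxy)-6-ethenylphenyl](propan-2-ylidene)oxonium triflate | CC(C)=[O+]c1c(C=C)cc(Br)cc1O[Si](C)(C)C(C)(C)C.[O-]S(=O)(=O)C(F)(F)F | intermediate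
6 | 6-bromo-8-(tert-butyldimethylsilyloxy)-2,2-dimethyl-3,4-dihydro-2H-chromen-4-ylium triflate | CC1(C)C[CH+]c2cc(Br)cc(O[Si](C)(C)C(C)(C)C)c2O1.[O-]S(=O)(=O)C(F)(F)F | intermediate
7 | [(6-bromo-2,2-dimethyl-2H-chromen-8-yl)oxy](tert-butyl)dimethylsilane | CC1(C)C=Cc2cc(Br)cc(O[Si](C)(C)C(C)(C)C)c2O1 | intermediate
8 | tert-butyldimethyl{[2,2-dimethyl-6-(4,4,5,5-tetramethyl-1,3,2-dioxaborolan-2-yl)-2H-chromen-8-yl]oxy}silane | CC1(C)C=Cc2cc(B3OC(C)(C)C(C)(C)O3)cc(O[Si](C)(C)C(C)(C)C)c2O1 | intermediate
9 | 1-(2,4-dihydroxy-6-methoxyphenyl)ethan-1-one | COc1cc(O)cc(O)c1C(C)=O | starting material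
10 | 1-{2-hydroxy-6-methoxy-4-[(triisopropylsilyl)oxy]phenyl}ethan-1-one | COc1cc(O[Si](C(C)C)(C(C)C)C(C)C)cc(O)c1C(C)=O | intermediate
11 | (E)-3-(dimethylamino)-1-{2-hydroxy-6-methoxy-4-[(triisopropylsilyl)oxy]phenyl}prop-2-en-1-one | COc1cc(O[Si](C(C)C)(C(C)C)C(C)C)cc(O)c1C(=O)/C=C/N(C)C | intermediate
12 | 3-iodo-5-methoxy-7-[(triisopropylsilyl)oxy]-4H-chromen-4-one | COc1cc(O[Si](C(C)C)(C(C)C)C(C)C)cc2occ(I)c(=O)c12 | intermediate
13 | 3-{8-[(tert-butyldimethylsilyl)oxy]-2,2-dimethyl-2H-chromen-6-yl}-5-methoxy-7-[(triisopropylsilyl)oxy]-4H-chromen-4-one | COc1cc(O[Si](C(C)C)(C(C)C)C(C)C)cc2occ(-c3cc(O[Si](C)(C)C(C)(C)C)c4OC(C)(C)C=Cc4c3)c(=O)c12 | intermediate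
14 | lithium 3-{8-[(tert-butyldimethylsilyl)oxy]-2,2-dimethyl-2H-chromen-6-yl}-5-methoxy-7-[(triisopropylsilyl)oxy]-2H-chromen-4-olate | COc1cc(O[Si](C(C)C)(C(C)C)C(C)C)cc2OCC(c3cc(O[Si](C)(C)C(C)(C)C)c4OC(C)(C)C=Cc4c3)=C([O-])c12.[Li+] | intermediate
15 | rac-3-{8-[(tert-butyldimethylsilyl)oxy]-2,2-dimethyl-2H-chromen-6-yl}-5-methoxy-7-[(triisopropylsilyl)oxy]chroman-4-one | COc1cc(O[Si](C(C)C)(C(C)C)C(C)C)cc2OCC(c3cc(O[Si](C)(C)C(C)(C)C)c4OC(C)(C)C=Cc4c3)C(=O)c12 | intermediate
16 | (3S,4S)-3-{8-[(tert-butyldimethylsilyl)oxy]-2,2-dimethyl-2H-chromen-6-yl}-5-methoxy-7-[(triisopropylsilyl)oxy]chroman-4-ol | COc1cc(O[Si](C(C)C)(C(C)C)C(C)C)cc2c1[C@@H](O)[C@@H](c1cc(O[Si](C)(C)C(C)(C)C)c3c(c1)C=CC(C)(C)O3)CO2 | intermediate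
17 | (3S)-3-{8-[(tert-butyldimethylsilyl)oxy]-2,2-dimethyl-2H-chromen-6-yl}-5-methoxy-7-[(triisopropylsilyl)oxy]chroman-4-one | COc1cc(O[Si](C(C)C)(C(C)C)C(C)C)cc2c1C(=O)[C@@H](c1cc(O[Si](C)(C)C(C)(C)C)c3c(c1)C=CC(C)(C)O3)CO2 | intermediate
18 | (3S)-7-hydroxy-3-(8-hydroxy-2,2-dimethyl-2H-chromen-6-yl)-5-methoxychroman-4-one | COc1cc(O)cc2c1C(=O)[C@@H](c1cc(O)c3c(c1)C=CC(C)(C)O3)CO2 | target

**Summary**

Total step count: 12. Longest linear sequence: 10 steps (steps 1–5, then 8–12).

Steps most likely to fail:

1. Step 4 (the step under the new-method label). The ketal may not ionise under conditions mild enough for the styrene, or the vinyl group may oligomerise before the ring closes. The fallback uses known chemistry and sets out from compound 2. Selective silylation of the 3-hydroxyl, which is not hydrogen-bonded (TBSCl, imidazole, CH2Cl2), should give 5-bromo-3-[(tert-butyldimethylsilyl)oxy]-2-hydroxybenzaldehyde F1. Addition of excess 2-methylprop-1-enylmagnesium bromide in THF at low temperature should give rac-4-bromo-2-[(tert-butyldimethylsilyl)oxy]-6-(1-hydroxy-3-methylbut-2-en-1-yl)phenol F2. Mild dehydration (PPTS, toluene, 60 °C) should generate the vinyl ortho-quinone methide, which closes by oxa-6π electrocyclisation. The fallback comes back to the route at compound 7.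

2. Step 10. Hydride transfer to the electron-rich ketone flanked by the peri methoxy group may be slow, leading to incomplete conversion or to loss of the benzylic alcohol by ionisation. The fallback sets out from compound 15. Enolisation with LiHMDS and O-acylation with allyl chloroformate should give prop-2-en-1-yl 3-{8-[(tert-butyldimethylsilyl)oxy]-2,2-dimethyl-2H-chromen-6-yl}-5-methoxy-7-[(triisopropylsilyl)oxy]-2H-chromen-4-yl carbonate F3. Decarboxylative asymmetric protonation of the derived palladium enolate (Pd2(dba)3, the t-BuPHOX antipode that gives the (3S)-ketone, Meldrum's acid, 1,4-dioxane) then sets C3 directly at the ketone level. This fallback carries its own risk, since selectivity may be modest for an aryl group without ortho substituents. It comes back at compound 17 and bypasses compound 16.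

3. Step 2. Ketalisation of the hydrogen-bonded, electron-poor catechol may stall, and the aldehyde may be acetalised in competition. The fallback sets out from compound 2 and reverses the order of events. Wittig methylenation with excess ylide (Ph3PCH3Br, KOt-Bu, 3.3 equiv) should give 5-bromo-3-ethenylbenzene-1,2-diol F4. This formyl-free catechol is then ketalised under mild acid (2,2-dimethoxypropane, PPTS, toluene). The fallback comes back at compound 4.

**Further compounds**

F1 | step 4 | 5-bromo-3-[(tert-butyldimethylsilyl)oxy]-2-hydroxybenzaldehyde | CC(C)(C)[Si](C)(C)Oc1cc(Br)cc(C=O)c1O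
F2 | step 4 | rac-4-bromo-2-[(tert-butyldimethylsilyl)oxy]-6-(1-hydroxy-3-methylbut-2-en-1-yl)phenol | CC(C)=CC(O)c1cc(Br)cc(O[Si](C)(C)C(C)(C)C)c1O
F3 | step 10 | prop-2-en-1-yl 3-{8-[(tert-butyldimethylsilyl)oxy]-2,2-dimethyl-2H-chromen-6-yl}-5-methoxy-7-[(triisopropylsilyl)oxy]-2H-chromen-4-yl carbonate | COc1cc(O[Si](C(C)C)(C(C)C)C(C)C)cc2OCC(c3cc(O[Si](C)(C)C(C)(C)C)c4OC(C)(C)C=Cc4c3)=C(OC(=O)OCC=C)c12
F4 | step 2 | 5-bromo-3-ethenylbenzene-1,2-diol | Oc1cc(Br)cc(C=C)c1O
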